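The route rests on cutting the C1–C15 bond of the α-methylene-γ-lactone (cembrane numbering). Ring O–C16–C15(=C17)–C1–C14 is traced to a 3-methylidene oxolane made by 5-exo addition of a C15 vinyl radical, tethered through the C14 oxygen, to C1 of a C1=C2–C3=C4 dienoate. This single operation forms the five-membered ring with its exocyclic C17 methylene, sets C1 trans to the C13 chain from the C14 centre, and leaves the E C3=C4 enoate. The precursor is an acyclic (14S) 2-bromoallyl ether carrying the (11R,12R)-epoxide, the E,E-dienoate and a C6 phenyl sulfone that later closes the 14-membered ring at C5–C6.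

Key step: step 12

Remark on the chemistry: atom labels follow cembrane numbering (C1 ring-fusion CH; C14 lactone O–CH; C15, C16, C17 = lactone α-carbon, carbonyl, methylene; C11 CHCl; C12 C(OH)CH3; ring alkenes C3=C4 and C7=C8).
Remark on the chemistry: C6 is carried as a phenyl sulfone from step 1 because it deactivates C7=C8, so the asymmetric epoxidation touches only C11=C12, and it is the carbanion site for the C5–C6 closure; the epoxide is introduced only after the dienoate is built, so no γ,δ-epoxy alcohol able to close to an oxolane is formed.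
Remark on the chemistry: geranyl bromide, 2-bromoprop-2-en-1-ol, both phosphoranes, the D-fructose-derived ketone and Li2CuCl4 solution are assumed to be purchased.

Step 1
Reactants: 1 geranyl bromide [(2E)-1-bromo-3,7-dimethylocta-2,6-diene]
Product: 2 geranyl phenyl sulfone {[(2E)-3,7-dimethylocta-2,6-dien-1-yl]sulfonyl}benzene
Conditions: PhSO2Na (1.3 equiv), DMF, rt
Reagents that add atoms: sodium benzenesulfinate, [Na+].[O-]S(=O)c1ccccc1
Why: SN2 S-alkylation of the sulfinate by the primary allylic bromide should give the allylic sulfone with the 2E alkene unchanged.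

Step 2
Reactants: 2 geranyl phenyl sulfone
Product: 3 (2E,6E)-2,6-dimethyl-8-(phenylsulfonyl)octa-2,6-dien-1-ol
Conditions: SeO2 (0.2 equiv), t-BuOOH (3 equiv), salicylic acid (0.1 equiv), CH2Cl2, rt
Reagents that add atoms: tert-butyl hydroperoxide, CC(C)(C)OO (oxygen relayed by catalytic SeO2)
Why: Riley-type allylic oxidation (ene reaction, then [2,3]-sigmatropic shift) should hydroxylate the E-methyl group of the terminal trisubstituted alkene, the alkene next to the sulfonyl group being electronically deactivated.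

Step 3
Reactants: 3 (2E,6E)-2,6-dimethyl-8-(phenylsulfonyl)octa-2,6-dien-1-ol
Product: 4 {[(2E,6E)-8-iodo-3,7-dimethylocta-2,6-dien-1-yl]sulfonyl}benzene
Conditions: PPh3, I2, imidazole, CH2Cl2, 0 °C, dark
Reagents that add atoms: iodine, II
Why: Appel-type iodination, in which iodide displaces the alkoxyphosphonium ion of the primary allylic alcohol by SN2 under buffered conditions, should keep the E alkene; the iodide is used at once.

Step 4
Reactants: 5 2-bromoprop-2-en-1-ol; 6 bromoacetic acid
Product: 7 [(2-bromoprop-2-en-1-yl)oxy]acetic acid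
Conditions: NaH (2.5 equiv), THF, 0 °C → rt; aq. HCl work-up
Reagents that add atoms: none
Why: Williamson ether synthesis, the sodium alkoxide of 5 displacing bromide from sodium bromoacetate, should give the ether acid after acidification.

Step 5
Reactants: 7 [(2-bromoprop-2-en-1-yl)oxy]acetic acid; 8 (R)-4-benzyl-1,3-oxazolidin-2-one
Product: 10 (4R)-4-benzyl-3-{[(2-bromoprop-2-en-1-yl)oxy]acetyl}-1,3-oxazolidin-2-one, via mixed pivalic anhydride 9 (not isolated)
Conditions: t-BuCOCl, Et3N, THF, −20 °C; then LiCl, 8, −20 °C → rt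
Reagents that add atoms: none
Why: N-acylation through the mixed anhydride, which is attacked at the unhindered glycolyl carbonyl under LiCl/Et3N activation, should give the imide without touching the auxiliary centre.

Step 6
Reactants: 10 (4R)-4-benzyl-3-{[(2-bromoprop-2-en-1-yl)oxy]acetyl}-1,3-oxazolidin-2-one (1.5 equiv); 4 {[(2E,6E)-8-iodo-3,7-dimethylocta-2,6-dien-1-yl]sulfonyl}benzene
Product: 12 (4R)-4-benzyl-3-[(2S,4E,8E)-2-[(2-bromoprop-2-en-1-yl)oxy]-4,8-dimethyl-10-(phenylsulfonyl)deca-4,8-dienoyl]-1,3-oxazolidin-2-one, via sodium Z-enolate 11 (not isolated)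
Conditions: NaN(SiMe3)2 (0.95 equiv relative to 10), THF, −78 °C; then 4, −78 → −45 °C
Reagents that add atoms: none
Why: Evans-type glycolate alkylation, in which the chelated Z sodium enolate is alkylated by the allylic iodide on the face opposite the benzyl group, should set C14 as S; base is kept below one equivalent so that the sulfonyl CH2 of 4 is not deprotonated.

Step 7
Reactants: 12 the alkylated imide
Product: 13 (2S,4E,8E)-2-[(2-bromoprop-2-en-1-yl)oxy]-4,8-dimethyl-10-(phenylsulfonyl)deca-4,8-dien-1-ol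
Conditions: LiBH4, MeOH (1 equiv), Et2O, 0 °C
Reagents that add atoms: none
Why: Reductive cleavage of the N-acyl oxazolidinone by hydride attack at the exocyclic carbonyl should give the primary alcohol and release the auxiliary without touching C14, the vinyl bromide or the sulfone.

Step 8
Reactants: 13 the primary alcohol
Product: 14 (2S,4E,8E)-2-[(2-bromoprop-2-en-1-yl)oxy]-4,8-dimethyl-10-(phenylsulfonyl)deca-4,8-dienal
Conditions: Dess–Martin periodinane, CH2Cl2, 0 °C → rt
Reagents that add atoms: none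
Why: Dess–Martin oxidation should give the α-alkoxy aldehyde under conditions too mild to epimerise C14; it is used crude in step 9.

Step 9
Reactants: 14 the α-alkoxy aldehyde; 15 (triphenylphosphoranylidene)acetaldehyde
Product: 16 (2E,4S,6E,10E)-4-[(2-bromoprop-2-en-1-yl)oxy]-6,10-dimethyl-12-(phenylsulfonyl)dodeca-2,6,10-trienal
Conditions: PhMe, 50 °C
Reagents that add atoms: none
Why: Wittig olefination with the stabilised formyl ylide under neutral conditions should give the E enal (C1=C2) and leave C14 intact.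

Step 10
Reactants: 16 the E enal; 17 ethyl 2-(triphenylphosphoranylidene)propanoate
Product: 18 ethyl (2E,4E,6S,8E,12E)-6-[(2-bromoprop-2-en-1-yl)oxy]-2,8,12-trimethyl-14-(phenylsulfonyl)tetradeca-2,4,8,12-tetraenoate
Conditions: CH2Cl2, rt
Reagents that add atoms: none
Why: Wittig olefination of the enal with the stabilised α-methyl ylide is 1,2-selective and should give the E trisubstituted C3=C4 alkene, completing the E,E-dienoate.

Step 11
Reactants: 18 the E,E-dienoate
Product: 19 ethyl (2E,4E,6S)-6-[(2-bromoprop-2-en-1-yl)oxy]-2-methyl-7-{(2R,3R)-2-methyl-3-[(3E)-3-methyl-5-(phenylsulfonyl)pent-3-en-1-yl]oxiran-2-yl}hepta-2,4-dienoate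
Conditions: 1,2:4,5-di-O-isopropylidene-β-D-erythro-2,3-hexodiulo-2,6-pyranose (0.3 equiv), Oxone (2KHSO5·KHSO4·K2SO4), K2CO3, Bu4NHSO4, MeCN/CH2(OMe)2, aq. Na2B4O7 buffer (pH 10.5), 0 °C
Reagents that add atoms: potassium peroxymonosulfate, [K+].[O-]S(=O)(=O)OO
Why: Shi asymmetric epoxidation, in which the chiral dioxirane transfers oxygen through a spiro transition state to the only electron-rich alkene, C11=C12, should give the (11R,12R)-epoxide by reagent control, the sulfonyl-flanked alkene, the ester-conjugated diene and the vinyl bromide being too electron-poor to compete.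

Step 12
Reactants: 19 the (14S) 2-bromoallyl ether with (11R,12R)-epoxide, E,E-dienoate and C6 sulfone
Product: 20 ethyl (2E)-2-methyl-4-[(2S,3R)-4-methylidene-2-({(2R,3R)-2-methyl-3-[(3E)-3-methyl-5-(phenylsulfonyl)pent-3-en-1-yl]oxiran-2-yl}methyl)oxolan-3-yl]but-2-enoate
Conditions: Bu3SnH (1.3 equiv) and AIBN (0.2 equiv) added over 5 h, PhH (0.01 M), 80 °C
Reagents that add atoms: none
Why: Bu3Sn• abstracts bromine from C15, the sp2 vinyl radical adds to C1 of the dienoate, and the ester-delocalised C2–C3–C4 allyl radical, whose C3–C4 bond keeps its E geometry, should take hydrogen from Bu3SnH at the less hindered secondary terminus C2, giving the conjugated enoate and carrying the chain. The closest known reaction type is the tin hydride cyclisation of 2-bromoallyl ethers of allylic alcohols to 3-methylidene oxolanes. The oxolane closes in the 5-exo-trig mode, since attack at C2 (6-endo) would give an unstabilised radical. C1 is controlled by the existing C14 centre: in the chair-like transition state the C13 chain lies pseudo-equatorial and allylic strain turns the diene away from it, so C2 ends trans to C13, which is 1R from 14S. The step needs ring closure to outrun direct reduction of the vinyl radical, 1,5-hydrogen transfer from C13 and addition of tin radicals to the allyl sulfone; the electron-poor diene as a fast acceptor, slow hydride addition at high dilution, the epoxide in place of a C11=C12 alkene (so the C13 hydrogens are not allylic) and the hindered C8 terminus of the sulfonyl allyl unit should secure this.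

Step 13
Reactants: 20 the 3-methylidene oxolane enoate
Product: 21 (2E)-2-methyl-4-[(2S,3R)-4-methylidene-2-({(2R,3R)-2-methyl-3-[(3E)-3-methyl-5-(phenylsulfonyl)pent-3-en-1-yl]oxiran-2-yl}methyl)oxolan-3-yl]but-2-en-1-ol
Conditions: i-Bu2AlH (2.5 equiv), CH2Cl2, −78 °C
Reagents that add atoms: none
Why: 1,2-Reduction of the enoate by i-Bu2AlH at low temperature should give the E allylic alcohol, with epoxide, allyl ether and sulfone inert at −78 °C.

Step 14
Reactants: 21 the C5 allylic alcohol
Product: 23 (2S,3R)-3-[(2E)-4-bromo-3-methylbut-2-en-1-yl]-4-methylidene-2-({(2R,3R)-2-methyl-3-[(3E)-3-methyl-5-(phenylsulfonyl)pent-3-en-1-yl]oxiran-2-yl}methyl)oxolane, via allylic mesylate 22 (not isolated)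
Conditions: MsCl, Et3N, THF, −40 °C; then LiBr, −40 → 0 °C
Reagents that add atoms: lithium bromide, [Li+].[Br-]
Why: Mesylation followed by SN2 displacement with bromide (Finkelstein-type) should give the primary allylic bromide under non-acidic conditions that spare the epoxide and keep the E geometry.

Step 15
Reactants: 23 the C5 allylic bromide with C6 sulfone
Product: 25 macrocyclic sulfone (1R,11R,12R,14S)-11,12:14,16-diepoxy-6-(phenylsulfonyl)cembra-3E,7E,15(17)-triene as both C6 epimers, via potassium sulfonyl carbanion 24 (not isolated)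
Conditions: 23 added over 6 h to KN(SiMe3)2 (1.5 equiv), THF (0.002 M), −40 → 0 °C
Reagents that add atoms: none
Why: Intramolecular SN2 alkylation of the sulfonyl-stabilised allyl anion at its α-carbon C6 by the primary allylic bromide at C5 under high dilution should close the 14-membered ring; the epoxide is geometrically out of reach of C6 and the new C6 centre is removed in step 16.

Step 16
Reactants: 25 the macrocyclic sulfone
Product: 26 (1R,11R,12R,14S)-11,12:14,16-diepoxycembra-3E,7E,15(17)-triene (14-membered ring fused to the 3-methylidene oxolane and the oxirane)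
Conditions: PdCl2[Ph2P(CH2)3PPh2] (0.1 equiv), LiBHEt3 (2.5 equiv), THF, −20 → 0 °C
Reagents that add atoms: none
Why: Palladium-catalysed hydride desulfonylation, in which zerovalent palladium formed in situ ionises the allylic C6–S bond to an η3-allyl complex and hydride enters at the less substituted terminus C6, should keep the E C7=C8 alkene and merge both C6 epimers, the short cold exposure sparing the trisubstituted epoxide.

Step 17
Reactants: 26 the macrocyclic methylidene oxolane
Product: 27 (1R,11R,12R,14S)-11,12-epoxycembra-3E,7E,15(17)-trien-16,14-olide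
Conditions: CrO3 (15 equiv), pyridine (30 equiv), CH2Cl2, rt (CrO3·2C5H5N formed in the flask)
Reagents that add atoms: chromium trioxide, O=[Cr](=O)=O
Why: Allylic oxidation with the hexavalent chromium–pyridine complex should convert the C16 methylene, activated by both the ring oxygen and the C15=C17 alkene, into the lactone carbonyl faster than the plain allylic positions of the large ring, and the epoxide is stable to this neutral reagent.

Step 18
Reactants: 27 the epoxy α-methylene lactone
Product: 28 (1R,11S,12R,14S)-11-chloro-12-hydroxycembra-3E,7E,15(17)-trien-16,14-olide (CNP0247658.1)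
Conditions: Li2CuCl4 (0.1 M in THF, 2 equiv), THF, 0 °C → rt; aq. NH4Cl
Reagents that add atoms: dilithium tetrachlorocuprate, [Li+].[Li+].[Cl-].[Cl-].[Cl-].[Cl-].[Cu+2]
Why: Nucleophilic epoxide opening by the chlorocuprate, with chloride attacking the less hindered secondary C11 by SN2, should invert C11 (11R to 11S) and keep the C12–O bond, giving the 12R tertiary alcohol.

Compound list
1 | geranyl bromide, (2E)-1-bromo-3,7-dimethylocta-2,6-diene | CC(C)=CCC/C(C)=C/CBr | starting material
2 | geranyl phenyl sulfone, {[(2E)-3,7-dimethylocta-2,6-dien-1-yl]sulfonyl}benzene | CC(C)=CCC/C(C)=C/CS(=O)(=O)c1ccccc1 | intermediate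
3 | (2E,6E)-2,6-dimethyl-8-(phenylsulfonyl)octa-2,6-dien-1-ol | OC/C(C)=C/CC/C(C)=C/CS(=O)(=O)c1ccccc1 | intermediate
4 | {[(2E,6E)-8-iodo-3,7-dimethylocta-2,6-dien-1-yl]sulfonyl}benzene | IC/C(C)=C/CC/C(C)=C/CS(=O)(=O)c1ccccc1 | intermediate
5 | 2-bromoprop-2-en-1-ol | C=C(Br)CO | starting material
6 | bromoacetic acid | OC(=O)CBr | starting material
7 | [(2-bromoprop-2-en-1-yl)oxy]acetic acid | C=C(Br)COCC(=O)O | intermediate
8 | (R)-4-benzyl-1,3-oxazolidin-2-one | O=C1N[C@H](Cc2ccccc2)CO1 | starting material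
9 | [(2-bromoprop-2-en-1-yl)oxy]acetic pivalic anhydride (not isolated) | C=C(Br)COCC(=O)OC(=O)C(C)(C)C | intermediate
10 | (4R)-4-benzyl-3-{[(2-bromoprop-2-en-1-yl)oxy]acetyl}-1,3-oxazolidin-2-one | C=C(Br)COCC(=O)N1[C@H](Cc2ccccc2)COC1=O | intermediate
11 | sodium Z-enolate of 10 (not isolated) | C=C(Br)CO/C=C(\[O-])N1[C@H](Cc2ccccc2)COC1=O.[Na+] | intermediate
12 | (4R)-4-benzyl-3-[(2S,4E,8E)-2-[(2-bromoprop-2-en-1-yl)oxy]-4,8-dimethyl-10-(phenylsulfonyl)deca-4,8-dienoyl]-1,3-oxazolidin-2-one | C=C(Br)CO[C@H](C(=O)N1[C@H](Cc2ccccc2)COC1=O)C/C(C)=C/CC/C(C)=C/CS(=O)(=O)c1ccccc1 | intermediate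
13 | (2S,4E,8E)-2-[(2-bromoprop-2-en-1-yl)oxy]-4,8-dimethyl-10-(phenylsulfonyl)deca-4,8-dien-1-ol | C=C(Br)CO[C@H](CO)C/C(C)=C/CC/C(C)=C/CS(=O)(=O)c1ccccc1 | intermediate
14 | (2S,4E,8E)-2-[(2-bromoprop-2-en-1-yl)oxy]-4,8-dimethyl-10-(phenylsulfonyl)deca-4,8-dienal | C=C(Br)CO[C@H](C=O)C/C(C)=C/CC/C(C)=C/CS(=O)(=O)c1ccccc1 | intermediate
15 | (triphenylphosphoranylidene)acetaldehyde | O=CC=P(c1ccccc1)(c1ccccc1)c1ccccc1 | starting material
16 | (2E,4S,6E,10E)-4-[(2-bromoprop-2-en-1-yl)oxy]-6,10-dimethyl-12-(phenylsulfonyl)dodeca-2,6,10-trienal | C=C(Br)CO[C@H](/C=C/C=O)C/C(C)=C/CC/C(C)=C/CS(=O)(=O)c1ccccc1 | intermediate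
17 | ethyl 2-(triphenylphosphoranylidene)propanoate | CCOC(=O)C(C)=P(c1ccccc1)(c1ccccc1)c1ccccc1 | starting material
18 | ethyl (2E,4E,6S,8E,12E)-6-[(2-bromoprop-2-en-1-yl)oxy]-2,8,12-trimethyl-14-(phenylsulfonyl)tetradeca-2,4,8,12-tetraenoate | C=C(Br)CO[C@H](/C=C/C=C(\C)C(=O)OCC)C/C(C)=C/CC/C(C)=C/CS(=O)(=O)c1ccccc1 | intermediate
19 | ethyl (2E,4E,6S)-6-[(2-bromoprop-2-en-1-yl)oxy]-2-methyl-7-{(2R,3R)-2-methyl-3-[(3E)-3-methyl-5-(phenylsulfonyl)pent-3-en-1-yl]oxiran-2-yl}hepta-2,4-dienoate (key-step precursor) | C=C(Br)CO[C@H](/C=C/C=C(\C)C(=O)OCC)C[C@@]1(C)O[C@@H]1CC/C(C)=C/CS(=O)(=O)c2ccccc2 | intermediate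
20 | ethyl (2E)-2-methyl-4-[(2S,3R)-4-methylidene-2-({(2R,3R)-2-methyl-3-[(3E)-3-methyl-5-(phenylsulfonyl)pent-3-en-1-yl]oxiran-2-yl}methyl)oxolan-3-yl]but-2-enoate (key-step product) | C=C1CO[C@@H](C[C@@]2(C)O[C@@H]2CC/C(C)=C/CS(=O)(=O)c3ccccc3)[C@@H]1C/C=C(\C)C(=O)OCC | intermediate
21 | (2E)-2-methyl-4-[(2S,3R)-4-methylidene-2-({(2R,3R)-2-methyl-3-[(3E)-3-methyl-5-(phenylsulfonyl)pent-3-en-1-yl]oxiran-2-yl}methyl)oxolan-3-yl]but-2-en-1-ol | C=C1CO[C@@H](C[C@@]2(C)O[C@@H]2CC/C(C)=C/CS(=O)(=O)c3ccccc3)[C@@H]1C/C=C(\C)CO | intermediate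
22 | methanesulfonate of 21 (not isolated) | C=C1CO[C@@H](C[C@@]2(C)O[C@@H]2CC/C(C)=C/CS(=O)(=O)c3ccccc3)[C@@H]1C/C=C(\C)COS(C)(=O)=O | intermediate
23 | (2S,3R)-3-[(2E)-4-bromo-3-methylbut-2-en-1-yl]-4-methylidene-2-({(2R,3R)-2-methyl-3-[(3E)-3-methyl-5-(phenylsulfonyl)pent-3-en-1-yl]oxiran-2-yl}methyl)oxolane | C=C1CO[C@@H](C[C@@]2(C)O[C@@H]2CC/C(C)=C/CS(=O)(=O)c3ccccc3)[C@@H]1C/C=C(\C)CBr | intermediate
24 | potassium salt of the C6 sulfonyl carbanion of 23 (not isolated) | C=C1CO[C@@H](C[C@@]2(C)O[C@@H]2CC/C(C)=C/[CH-]S(=O)(=O)c3ccccc3)[C@@H]1C/C=C(\C)CBr.[K+] | intermediate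
25 | (1R,11R,12R,14S)-11,12:14,16-diepoxy-6-(phenylsulfonyl)cembra-3E,7E,15(17)-triene, both C6 epimers | C=C1CO[C@H]2C[C@@]3(C)O[C@@H]3CC/C(C)=C/C(S(=O)(=O)c4ccccc4)C/C(C)=C/C[C@H]12 | intermediate
26 | (1R,11R,12R,14S)-11,12:14,16-diepoxycembra-3E,7E,15(17)-triene | C=C1CO[C@H]2C[C@@]3(C)O[C@@H]3CC/C(C)=C/CC/C(C)=C/C[C@H]12 | intermediate
27 | (1R,11R,12R,14S)-11,12-epoxycembra-3E,7E,15(17)-trien-16,14-olide | C=C1C(=O)O[C@H]2C[C@@]3(C)O[C@@H]3CC/C(C)=C/CC/C(C)=C/C[C@H]12 | intermediate
28 | (1R,11S,12R,14S)-11-chloro-12-hydroxycembra-3E,7E,15(17)-trien-16,14-olide, CNP0247658.1 | C=C1C(=O)O[C@H]2C[C@@](C)(O)[C@@H](Cl)CC/C(C)=C/CC/C(C)=C/C[C@H]12 | target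

Total step count: 18. Longest linear sequence: 16 steps (steps 1–3, then 6–18).

Steps most likely to fail

Step 12. Hydrogen may be delivered to the ester-bearing terminus C4 of the allyl radical instead of C2, which would deconjugate the ester and lose the defined C3=C4 geometry. The C14 centre may also steer C1 incompletely, and the vinyl radical may be reduced before it closes. The fallback sets out from 14 and returns to 20. It shortens the acceptor to a simple enoate, whose cyclised radical can only be reduced at C2, and builds C3=C4 afterwards. Wittig olefination of 14 with ethyl (triphenylphosphoranylidene)acetate (CH2Cl2, rt) should give ethyl (2E,4S,6E,10E)-4-[(2-bromoprop-2-en-1-yl)oxy]-6,10-dimethyl-12-(phenylsulfonyl)dodeca-2,6,10-trienoate F1. Epoxidation under the conditions of step 11 should give ethyl (2E,4S)-4-[(2-bromoprop-2-en-1-yl)oxy]-5-{(2R,3R)-2-methyl-3-[(3E)-3-methyl-5-(phenylsulfonyl)pent-3-en-1-yl]oxiran-2-yl}pent-2-enoate F2. Bu3SnH/AIBN as in step 12 should close the ring 5-exo to ethyl [(2S,3R)-4-methylidene-2-({(2R,3R)-2-methyl-3-[(3E)-3-methyl-5-(phenylsulfonyl)pent-3-en-1-yl]oxiran-2-yl}methyl)oxolan-3-yl]acetate F3. i-Bu2AlH (1.1 equiv, PhMe, −78 °C) should stop at [(2S,3R)-4-methylidene-2-({(2R,3R)-2-methyl-3-[(3E)-3-methyl-5-(phenylsulfonyl)pent-3-en-1-yl]oxiran-2-yl}methyl)oxolan-3-yl]acetaldehyde F4. Wittig olefination of F4 with 17 then gives 20.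

Step 15. Intermolecular alkylation may give oligomers, the base may cause 1,4-elimination of HBr from the allylic bromide, or the allyl anion may alkylate at its γ-carbon. The fallback sets out from 21 and returns to 25 and makes no new compound (F0). Alcohol 21 itself is cyclised by a Mitsunobu-type dehydrative C-alkylation with Bu3P=CHCN in toluene at 100 °C under high dilution. The phosphorane converts the allylic alcohol into an alkoxyphosphonium ion, and the released cyanomethyl anion deprotonates the sulfone only as the electrophile forms, so neither a strong amide base nor an allylic halide is present.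

Step 18. Chloride may enter at the tertiary C12 if the Lewis-acidic salt loosens the C12–O bond, and the C7=C8 alkene may attack the activated epoxide across the ring. The exocyclic enoate of the lactone may also take up nucleophiles, which narrows the choice of chloride sources. The fallback sets out from 26 and returns to 28 by exchanging the last two operations. Opening the epoxide of 26, which has no Michael acceptor, with LiCl/AcOH in THF (or Li2CuCl4) should give (1R,11S,12R,14S)-11-chloro-14,16-epoxycembra-3E,7E,15(17)-trien-12-ol F5. Oxidation of F5 with CrO3·2C5H5N as in step 17, to which the tertiary alcohol and the secondary chloride are inert, then gives 28.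

Further compounds
F1 | step 12 | ethyl (2E,4S,6E,10E)-4-[(2-bromoprop-2-en-1-yl)oxy]-6,10-dimethyl-12-(phenylsulfonyl)dodeca-2,6,10-trienoate | C=C(Br)CO[C@H](/C=C/C(=O)OCC)C/C(C)=C/CC/C(C)=C/CS(=O)(=O)c1ccccc1
F2 | step 12 | ethyl (2E,4S)-4-[(2-bromoprop-2-en-1-yl)oxy]-5-{(2R,3R)-2-methyl-3-[(3E)-3-methyl-5-(phenylsulfonyl)pent-3-en-1-yl]oxiran-2-yl}pent-2-enoate | C=C(Br)CO[C@H](/C=C/C(=O)OCC)C[C@@]1(C)O[C@@H]1CC/C(C)=C/CS(=O)(=O)c2ccccc2
F3 | step 12 | ethyl [(2S,3R)-4-methylidene-2-({(2R,3R)-2-methyl-3-[(3E)-3-methyl-5-(phenylsulfonyl)pent-3-en-1-yl]oxiran-2-yl}methyl)oxolan-3-yl]acetate | C=C1CO[C@@H](C[C@@]2(C)O[C@@H]2CC/C(C)=C/CS(=O)(=O)c3ccccc3)[C@@H]1CC(=O)OCC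
F4 | step 12 | [(2S,3R)-4-methylidene-2-({(2R,3R)-2-methyl-3-[(3E)-3-methyl-5-(phenylsulfonyl)pent-3-en-1-yl]oxiran-2-yl}methyl)oxolan-3-yl]acetaldehyde | C=C1CO[C@@H](C[C@@]2(C)O[C@@H]2CC/C(C)=C/CS(=O)(=O)c3ccccc3)[C@@H]1CC=O
F0 | step 15 | none | none
F5 | step 18 | (1R,11S,12R,14S)-11-chloro-14,16-epoxycembra-3E,7E,15(17)-trien-12-ol | C=C1CO[C@H]2C[C@@](C)(O)[C@@H](Cl)CC/C(C)=C/CC/C(C)=C/C[C@H]12
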